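**Plan** (flavanone numbering: O1, C2, C3, C4, C4a, C5–C8, C8a; ring B primed; geranyl = (2E)-3,7-dimethylocta-2,6-dien-1-yl)
1. Retrosynthesis: after removal of three aryl silyl ethers, ring C is cut at C4–C4a and C2–C3 in one operation, giving an O-aryl oxocarbenium ion (ring A–O1+=C2H–ring B) and a glycolic acid ketene acetal (C3=C4). Then O1–C2 (phenol plus alpha-chloro ester of the ring B aldehyde), C3'–geranyl (phenoxide C-alkylation) and C8a–O1 (C–H borylation/oxidation) are cut.
2. Enabling feature: O1 joins C8a of ring A to the benzylic C2 that carries the para-oxygenated ring B, so C4a=C8a–O1+=C2 is a stabilised 2-oxonia-diene. Its carbon terminus C4a is ortho to O1 and to the C5 oxygen and para to the C7 oxygen, the ring A phenol is symmetric (both ortho positions are the same), and C3/C4 carry the oxygen pattern of glycolic acid.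
3. Forward: rings A and B are bought as benzene rings and dressed separately, then joined through O1–C2 as an acetal acetate. Ring C, the only ring made, closes in step 9 by a catalytic enantioselective oxa-Povarov-type [4+2]; fluoride then frees the phenols.
4. Stereochemistry: C2 is set in step 9 by the chiral counter-anion of the acid catalyst. C3 is set in the same step relative to C2, and 2,3-trans is also the thermodynamic arrangement (C3 is alpha to the C4 ketone). The E-olefin comes from geranyl bromide.
5. Helpers: acetate (leaving group at C2), the acetonide and O-silyl group of the ketene acetal (C4 arrives as a ketal and is released in the work-up of step 9), TBS and TIPS ethers (removed in step 10).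

Key step: step 9

Remark 1: compounds 1, 5, 6 and 11 are taken as commercial.
Remark 2: HX* is an imidodiphosphorimidate (IDPi) Brønsted acid built from two 3,3'-bis[3,5-bis(trifluoromethyl)phenyl]-1,1'-bi-2-naphthol units with N-trifluoromethanesulfonyl groups. The sense of induction with this ion pair cannot be predicted, so the (S,S)- or (R,R)-acid that gives the (2R) series is chosen in a test run.

**Step 1**
Reactants: 1 2-methylresorcinol
Product: 2 2,6-bis(tert-butyldimethylsilyloxy)toluene
Conditions: TBSCl (2.3 equiv), imidazole (5 equiv), DMF, rt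
Reagents that add atoms: tert-butyldimethylsilyl chloride, CC(C)(C)[Si](C)(C)Cl
Why: Imidazole-promoted O-silylation of both phenols gives silyl ethers that should survive borylation and acid and leave with fluoride at the end.

**Step 2**
Reactants: 2 2,6-bis(tert-butyldimethylsilyloxy)toluene
Product: 3 2-[3,5-bis(tert-butyldimethylsilyloxy)-4-methylphenyl]-4,4,5,5-tetramethyl-1,3,2-dioxaborolane
Conditions: [Ir(OMe)(cod)]2 (1.5 mol%), 4,4'-di-tert-butyl-2,2'-bipyridine (3 mol%), B2pin2 (1.0 equiv), hexane, 80 °C
Reagents that add atoms: bis(pinacolato)diboron, CC1(C)OB(OC1(C)C)B1OC(C)(C)C(C)(C)O1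
Why: Iridium-catalysed aromatic C–H borylation is sterically controlled and should take the only C–H without an ortho substituent, the one para to the methyl group.

**Step 3**
Reactants: 3 2-[3,5-bis(tert-butyldimethylsilyloxy)-4-methylphenyl]-4,4,5,5-tetramethyl-1,3,2-dioxaborolane
Product: 4 3,5-bis(tert-butyldimethylsilyloxy)-4-methylphenol
Conditions: Oxone (2KHSO5·KHSO4·K2SO4), acetone/H2O, rt, 10 min; aq. NaHSO3
Reagents that add atoms: potassium peroxymonosulfate (active salt of Oxone), [K+].[O-]S(=O)(=O)OO
Why: Peroxide oxidation of an arylboronate (1,2-shift of the aryl group from boron to oxygen) should give the phenol at the borylated carbon, and the short contact time spares the aryl silyl ethers.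

**Step 4**
Reactants: 5 4-hydroxybenzaldehyde; 6 geranyl bromide
Product: 7 3-geranyl-4-hydroxybenzaldehyde
Conditions: KOH (1.1 equiv), H2O, rt; then dilute HCl
Reagents that add atoms: none
Why: C-alkylation of a phenoxide in water (oxygen hydrogen-bonded, para position blocked) should place the geranyl group ortho to the hydroxyl by SN2 with retention of the E-olefin; the O-geranyl ether is the expected companion and is separated.

**Step 5**
Reactants: 7 3-geranyl-4-hydroxybenzaldehyde
Product: 8 3-geranyl-4-(triisopropylsilyloxy)benzaldehyde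
Conditions: TIPSCl (1.3 equiv), imidazole (3 equiv), DMF, rt
Reagents that add atoms: triisopropylsilyl chloride, CC(C)[Si](Cl)(C(C)C)C(C)C
Why: O-silylation of the phenol; the TIPS ether is chosen because it must survive AcCl/ZnCl2 and a para-silyloxybenzyl cation.

**Step 6**
Reactants: 8 3-geranyl-4-(triisopropylsilyloxy)benzaldehyde
Product: 9 chloro[3-geranyl-4-(triisopropylsilyloxy)phenyl]methyl acetate (racemic)
Conditions: AcCl (1.05 equiv), ZnCl2 (2 mol%), CH2Cl2, −20 → 0 °C; volatiles removed, used crude
Reagents that add atoms: acetyl chloride, CC(=O)Cl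
Why: Lewis-acid-catalysed addition of an acyl chloride across the aldehyde C=O (alpha-chloroalkyl ester formation) turns the future C2 into a carbon with one reactive (Cl) and one latent (OAc) leaving group.

**Step 7**
Reactants: 9 chloro[3-geranyl-4-(triisopropylsilyloxy)phenyl]methyl acetate; 4 3,5-bis(tert-butyldimethylsilyloxy)-4-methylphenol
Product: 10 [3,5-bis(tert-butyldimethylsilyloxy)-4-methylphenoxy][3-geranyl-4-(triisopropylsilyloxy)phenyl]methyl acetate (racemic)
Conditions: i-Pr2NEt (1.5 equiv), CH2Cl2, −40 → 0 °C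
Reagents that add atoms: none
Why: SN1-type O-alkylation of the phenol by the alpha-chloroalkyl ester (acyloxyalkyl aryl ether formation) under amine base, where the kinetic O-adduct is not re-ionised, forms the O1–C2 bond and leaves acetate as the only group a silyl Lewis acid will remove.

**Step 8**
Reactants: 11 2,2-dimethyl-1,3-dioxolan-4-one
Product: 12 tert-butyl[(2,2-dimethyl-1,3-dioxol-4-yl)oxy]dimethylsilane
Conditions: TBSOTf (1.1 equiv), Et3N (1.5 equiv), Et2O, 0 °C → rt; distilled
Reagents that add atoms: tert-butyldimethylsilyl trifluoromethanesulfonate, CC(C)(C)[Si](C)(C)OS(=O)(=O)C(F)(F)F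
Why: Soft enolisation of the activated lactone with a silyl triflate and triethylamine gives the cyclic silyl ketene acetal of fixed geometry.

**Step 9**
Reactants: 10 [3,5-bis(tert-butyldimethylsilyloxy)-4-methylphenoxy][3-geranyl-4-(triisopropylsilyloxy)phenyl]methyl acetate; 12 tert-butyl[(2,2-dimethyl-1,3-dioxol-4-yl)oxy]dimethylsilane
Product: 15 (2R,3R)-5,7-bis(tert-butyldimethylsilyloxy)-2-[3-geranyl-4-(triisopropylsilyloxy)phenyl]-3-hydroxy-6-methylchroman-4-one, via aryl oxocarbenium ion 13 (not isolated), via tricyclic silyl ketal 14 (not isolated)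
Conditions: 12 (2.2 equiv), HX* (3 mol%), toluene, −78 → −30 °C; then 0.5 M aq. citric acid, THF, 0 °C
Reagents that add atoms: none
Why: Proposed new method: HX* is silylated by 12 to TBS–X*, which takes acetate from 10 and gives the O-aryl oxocarbenium ion 13 paired with X*−; the CH carbon of ketene acetal 12 adds to C2, and the resulting silyloxy-dioxolanylium ion is trapped by C4a of ring A, so C2–C3 and C4–C4a form in one inverse-demand formal [4+2] event (2-oxonia-diene C4a=C8a–O1+=C2 plus the C3=C4 ketene acetal), the proton released re-forming TBS–X* from the second equivalent of 12. The closest known reaction types are the oxa-Povarov reaction of aryl oxocarbenium ions with alkenes and the counter-anion-directed enantioselective addition of silyl ketene acetals to oxocarbenium ions made from acetal acetates; capture of the carboxonium ion by the arene is the new part, argued from the high nucleophilicity of C4a (ortho to O1 and to the C5 oxygen, para to the C7 oxygen) and from the reversibility of silyl transfer, which keeps the carboxonium ion accessible until irreversible re-aromatisation. Ring C closes by a stepwise [4+2] whose second bond forms by 6-exo-trig attack of the arene on the C4 carboxonium carbon (a 6-endo Friedel–Crafts closure as seen from ring A). C2 is set in the C–C bond formation under control of the chiral counter-anion X*− (catalyst control); C3 follows from the relative topicity of that addition and, being alpha to the C4 ketone in 15, should converge on the more stable 2,3-trans diequatorial arrangement by enolisation if the kinetic selectivity is poor; the C4 ketal centre of 14 is lost on hydrolysis. The step needs chemoselective ionisation (secured by acetate as the only group that can leave as a silyl ester), attack through the CH carbon of 12 (secured by the two oxygen donors on its other olefinic carbon) and no regiochemical choice on ring A (the two ortho positions are equivalent and the para position carries the methyl group). The citric acid work-up then opens silyl ketal 14 with loss of acetone and silanol to give the hydroxy ketone.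

**Step 10**
Reactants: 15 (2R,3R)-5,7-bis(tert-butyldimethylsilyloxy)-2-[3-geranyl-4-(triisopropylsilyloxy)phenyl]-3-hydroxy-6-methylchroman-4-one
Product: 16 (2R,3R)-2-[3-geranyl-4-hydroxyphenyl]-3,5,7-trihydroxy-6-methylchroman-4-one (target)
Conditions: TBAF (3.5 equiv), AcOH (4 equiv), THF, 0 °C → rt
Reagents that add atoms: none
Why: Fluoride cleavage of the three aryl silyl ethers under acetic acid buffering avoids phenoxide-driven opening of ring C, so C2 and C3 should stay as set, and nothing acidic or reducing touches the geranyl chain.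

**Compound list**
1 | 2-methylresorcinol | Cc1c(O)cccc1O | starting material
2 | 2,6-bis(tert-butyldimethylsilyloxy)toluene | Cc1c(O[Si](C)(C)C(C)(C)C)cccc1O[Si](C)(C)C(C)(C)C | intermediate
3 | 2-[3,5-bis(tert-butyldimethylsilyloxy)-4-methylphenyl]-4,4,5,5-tetramethyl-1,3,2-dioxaborolane | Cc1c(O[Si](C)(C)C(C)(C)C)cc(B2OC(C)(C)C(C)(C)O2)cc1O[Si](C)(C)C(C)(C)C | intermediate
4 | 3,5-bis(tert-butyldimethylsilyloxy)-4-methylphenol | Cc1c(O[Si](C)(C)C(C)(C)C)cc(O)cc1O[Si](C)(C)C(C)(C)C | intermediate
5 | 4-hydroxybenzaldehyde | O=Cc1ccc(O)cc1 | starting material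
6 | geranyl bromide, (2E)-1-bromo-3,7-dimethylocta-2,6-diene | CC(C)=CCC/C(C)=C/CBr | starting material
7 | 3-geranyl-4-hydroxybenzaldehyde | CC(C)=CCC/C(C)=C/Cc1cc(C=O)ccc1O | intermediate
8 | 3-geranyl-4-(triisopropylsilyloxy)benzaldehyde | CC(C)=CCC/C(C)=C/Cc1cc(C=O)ccc1O[Si](C(C)C)(C(C)C)C(C)C | intermediate
9 | chloro[3-geranyl-4-(triisopropylsilyloxy)phenyl]methyl acetate, racemic | CC(C)=CCC/C(C)=C/Cc1cc(C(Cl)OC(C)=O)ccc1O[Si](C(C)C)(C(C)C)C(C)C | intermediate
10 | [3,5-bis(tert-butyldimethylsilyloxy)-4-methylphenoxy][3-geranyl-4-(triisopropylsilyloxy)phenyl]methyl acetate, racemic | CC(C)=CCC/C(C)=C/Cc1cc(C(OC(C)=O)Oc2cc(O[Si](C)(C)C(C)(C)C)c(C)c(O[Si](C)(C)C(C)(C)C)c2)ccc1O[Si](C(C)C)(C(C)C)C(C)C | intermediate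
11 | 2,2-dimethyl-1,3-dioxolan-4-one | CC1(C)OCC(=O)O1 | starting material
12 | tert-butyl[(2,2-dimethyl-1,3-dioxol-4-yl)oxy]dimethylsilane | CC1(C)OC=C(O[Si](C)(C)C(C)(C)C)O1 | intermediate
13 | O-aryl oxocarbenium ion from 10 by loss of acetate (cation of an ion pair, counter-anion X*−) | CC(C)=CCC/C(C)=C/Cc1cc(C=[O+]c2cc(O[Si](C)(C)C(C)(C)C)c(C)c(O[Si](C)(C)C(C)(C)C)c2)ccc1O[Si](C(C)C)(C(C)C)C(C)C | intermediate
14 | tricyclic silyl ketal: 15 with C4 as a ketal bearing OTBS and an isopropylidene bridge to the C3 oxygen (dioxolane cis-fused at C3–C4; aryl at C2 trans to the C3 oxygen) | CC(C)=CCC/C(C)=C/Cc1cc([C@H]2Oc3cc(O[Si](C)(C)C(C)(C)C)c(C)c(O[Si](C)(C)C(C)(C)C)c3[C@]4(O[Si](C)(C)C(C)(C)C)OC(C)(C)O[C@H]24)ccc1O[Si](C(C)C)(C(C)C)C(C)C | intermediate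
15 | (2R,3R)-5,7-bis(tert-butyldimethylsilyloxy)-2-[3-geranyl-4-(triisopropylsilyloxy)phenyl]-3-hydroxy-6-methylchroman-4-one | CC(C)=CCC/C(C)=C/Cc1cc([C@H]2Oc3cc(O[Si](C)(C)C(C)(C)C)c(C)c(O[Si](C)(C)C(C)(C)C)c3C(=O)[C@@H]2O)ccc1O[Si](C(C)C)(C(C)C)C(C)C | intermediate
16 | (2R,3R)-2-[3-geranyl-4-hydroxyphenyl]-3,5,7-trihydroxy-6-methylchroman-4-one | CC(C)=CCC/C(C)=C/Cc1cc([C@H]2Oc3cc(O)c(C)c(O)c3C(=O)[C@@H]2O)ccc1O | target

**Totals**
Total step count: 10. Longest linear sequence: 6 steps (steps 1, 2, 3, 7, 9, 10 from 1; equally steps 4, 5, 6, 7, 9, 10 from 5).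

**Steps most likely to fail**

1. Step 9. The silyl carboxonium ion may be quenched by silyl transfer faster than ring A attacks it, so the sequence stops at the open-chain lactone adduct. The ion pair may also give poor facial selectivity at C2, or the acid may re-ionise the C2–O1 bond. Fallback by known chemistry (chalcone epoxide route), setting out from 4 and 8 and coming back at 15: 4 is acetylated (Ac2O, pyridine) to 3,5-bis(tert-butyldimethylsilyloxy)-4-methylphenyl acetate F1. Photo-Fries rearrangement (254 nm, hexane; para position blocked, ortho positions equivalent) gives 1-[2,4-bis(tert-butyldimethylsilyloxy)-6-hydroxy-3-methylphenyl]ethanone F2. The chelated phenol is protected (MOMCl, i-Pr2NEt) as 1-[2,4-bis(tert-butyldimethylsilyloxy)-6-(methoxymethoxy)-3-methylphenyl]ethanone F3. Its lithium enolate (LiN(SiMe3)2, THF, −78 °C) adds to 8 to give the racemic aldol 3-hydroxy-3-[3-geranyl-4-(triisopropylsilyloxy)phenyl]-1-[2,4-bis(tert-butyldimethylsilyloxy)-6-(methoxymethoxy)-3-methylphenyl]propan-1-one F4, which is dehydrated (MsCl, Et3N) to the E-chalcone F5. Julia–Colonna epoxidation (poly-L-leucine, urea–H2O2, DBU, THF; the D-polymer if the sense proves opposite) attacks only the electron-poor enone olefin and should give the (2R,3S)-epoxy ketone F6. Selective MOM cleavage with ZnBr2/n-PrSH (CH2Cl2, 0 °C) frees the phenol, which opens the epoxide at the benzylic carbon with inversion (6-endo) to give 15.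

2. Step 7. C-alkylation of the ambident electron-rich phenol, acyl transfer from 9 to the phenol, or hydrolytic loss of the acetal acetate during isolation may prevail over O-alkylation. Fallback, setting out from 8 and 4 and coming back at 10: 8 is oxidised (NaClO2, NaH2PO4, 2-methyl-2-butene, t-BuOH/H2O; Pinnick) to 3-geranyl-4-(triisopropylsilyloxy)benzoic acid F7. This is esterified with 4 (DCC, DMAP, CH2Cl2) to 3,5-bis(tert-butyldimethylsilyloxy)-4-methylphenyl 3-geranyl-4-(triisopropylsilyloxy)benzoate F8. Reductive acetylation of the ester (i-Bu2AlH, CH2Cl2, −78 °C; then Ac2O, pyridine, DMAP, −78 → 0 °C) gives 10.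

3. Step 4. O-alkylation and double alkylation compete with ortho C-alkylation, so conversion into 7 may be low. Fallback, setting out from 5 and coming back at 8: 5 is brominated (Br2, AcOH) to 3-bromo-4-hydroxybenzaldehyde F9 and silylated (TIPSCl, imidazole, DMF) to 3-bromo-4-(triisopropylsilyloxy)benzaldehyde F10. Stille coupling with geranyltributylstannane (Pd(PPh3)4, DMF, 90 °C) fixes the position of the geranyl group by the carbon–bromine bond and gives 8.

**Further compounds**
F1 | step 9 | 3,5-bis(tert-butyldimethylsilyloxy)-4-methylphenyl acetate | CC(=O)Oc1cc(O[Si](C)(C)C(C)(C)C)c(C)c(O[Si](C)(C)C(C)(C)C)c1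
F2 | step 9 | 1-[2,4-bis(tert-butyldimethylsilyloxy)-6-hydroxy-3-methylphenyl]ethanone | CC(=O)c1c(O)cc(O[Si](C)(C)C(C)(C)C)c(C)c1O[Si](C)(C)C(C)(C)C
F3 | step 9 | 1-[2,4-bis(tert-butyldimethylsilyloxy)-6-(methoxymethoxy)-3-methylphenyl]ethanone | CC(=O)c1c(OCOC)cc(O[Si](C)(C)C(C)(C)C)c(C)c1O[Si](C)(C)C(C)(C)C
F4 | step 9 | 3-hydroxy-3-[3-geranyl-4-(triisopropylsilyloxy)phenyl]-1-[2,4-bis(tert-butyldimethylsilyloxy)-6-(methoxymethoxy)-3-methylphenyl]propan-1-one, racemic | CC(C)=CCC/C(C)=C/Cc1cc(C(O)CC(=O)c2c(OCOC)cc(O[Si](C)(C)C(C)(C)C)c(C)c2O[Si](C)(C)C(C)(C)C)ccc1O[Si](C(C)C)(C(C)C)C(C)C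
F5 | step 9 | (E)-3-[3-geranyl-4-(triisopropylsilyloxy)phenyl]-1-[2,4-bis(tert-butyldimethylsilyloxy)-6-(methoxymethoxy)-3-methylphenyl]prop-2-en-1-one | CC(C)=CCC/C(C)=C/Cc1cc(/C=C/C(=O)c2c(OCOC)cc(O[Si](C)(C)C(C)(C)C)c(C)c2O[Si](C)(C)C(C)(C)C)ccc1O[Si](C(C)C)(C(C)C)C(C)C
F6 | step 9 | [(2R,3S)-3-[3-geranyl-4-(triisopropylsilyloxy)phenyl]oxiran-2-yl][2,4-bis(tert-butyldimethylsilyloxy)-6-(methoxymethoxy)-3-methylphenyl]methanone | CC(C)=CCC/C(C)=C/Cc1cc([C@@H]2O[C@H]2C(=O)c2c(OCOC)cc(O[Si](C)(C)C(C)(C)C)c(C)c2O[Si](C)(C)C(C)(C)C)ccc1O[Si](C(C)C)(C(C)C)C(C)C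
F7 | step 7 | 3-geranyl-4-(triisopropylsilyloxy)benzoic acid | CC(C)=CCC/C(C)=C/Cc1cc(C(=O)O)ccc1O[Si](C(C)C)(C(C)C)C(C)C
F8 | step 7 | 3,5-bis(tert-butyldimethylsilyloxy)-4-methylphenyl 3-geranyl-4-(triisopropylsilyloxy)benzoate | CC(C)=CCC/C(C)=C/Cc1cc(C(=O)Oc2cc(O[Si](C)(C)C(C)(C)C)c(C)c(O[Si](C)(C)C(C)(C)C)c2)ccc1O[Si](C(C)C)(C(C)C)C(C)C
F9 | step 4 | 3-bromo-4-hydroxybenzaldehyde | O=Cc1ccc(O)c(Br)c1
F10 | step 4 | 3-bromo-4-(triisopropylsilyloxy)benzaldehyde | O=Cc1ccc(O[Si](C(C)C)(C(C)C)C(C)C)c(Br)c1
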